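**Retrosynthetic overview**

1. Lactone numbering: O1, C2 (carbonyl), C3 (carries the guaiacylmethyl group), C4 (carries the syringylmethyl group), C5 (OCH2). The target is (3R,4R), trans. Both phenols are carried as benzyl ethers and freed last; both arenes are bought, and the lactone is the only ring made.
2. Key disconnection: C2–C3 and O1–C5 are cut together. This removes the C2(=O)–O1 unit as a formate-derived carbon dioxide radical anion and opens the lactone to the acyclic chloride ArCH=CH–CH(CH2Ar')–CH2Cl (Ar = 4-benzyloxy-3-methoxyphenyl, Ar' = 4-benzyloxy-3,5-dimethoxyphenyl), which has one stereocentre, the future C4.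
3. Enabling feature: C3 is homobenzylic to the guaiacyl ring, so it is the β-carbon of a guaiacyl styrene, where radical carboxylation is anti-Markovnikov. C5 is a primary carbon 1,3 to C3, so the new carboxylate closes the ring 5-exo-tet. The trans C3/C4 arrangement is the thermodynamic one and follows from C4 by equilibration.
4. The C4 centre comes from auxiliary-controlled benzylation of a styrylacetic imide (from O-benzylvanillin by Wittig reaction) with the syringyl-type benzyl bromide (from syringaldehyde), then reduction and chlorination.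

Key step: step 9

Assumption: syringaldehyde, O-benzylvanillin, (2-carboxyethyl)triphenylphosphonium bromide and (4R)-4-benzyl-1,3-oxazolidin-2-one are taken as commercial.

**Route**

Step 1
Reactants: 1 syringaldehyde (4-hydroxy-3,5-dimethoxybenzaldehyde)
Product: 2 4-(benzyloxy)-3,5-dimethoxybenzaldehyde
Conditions: BnBr, K2CO3, DMF, 60 °C
Reagents that add atoms: benzyl bromide, BrCc1ccccc1
Why: Williamson ether synthesis on the phenoxide should protect the hindered phenol as a benzyl ether that lasts until the final hydrogenolysis.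

Step 2
Reactants: 2 4-(benzyloxy)-3,5-dimethoxybenzaldehyde
Product: 3 [4-(benzyloxy)-3,5-dimethoxyphenyl]methanol
Conditions: NaBH4, MeOH, 0 °C
Reagents that add atoms: none
Why: Borohydride reduction of the aryl aldehyde to the benzylic alcohol, with no other reducible group present.

Step 3
Reactants: 3 [4-(benzyloxy)-3,5-dimethoxyphenyl]methanol
Product: 4 4-(benzyloxy)-3,5-dimethoxybenzyl bromide
Conditions: PBr3, Et2O, 0 °C
Reagents that add atoms: phosphorus tribromide, BrP(Br)Br
Why: Bromination of the benzylic alcohol through its phosphite ester (SN2 by bromide); the labile electron-rich bromide should be used directly in step 6.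

Step 4
Reactants: 5 4-(benzyloxy)-3-methoxybenzaldehyde (O-benzylvanillin), 6 (2-carboxyethyl)triphenylphosphonium bromide
Product: 8 (3E)-4-[4-(benzyloxy)-3-methoxyphenyl]but-3-enoic acid, via phosphonium ylide 7 (not isolated)
Conditions: 6, NaN(SiMe3)2 (2 equiv), THF, 0 °C; then 5, 0 to 20 °C; aq. HCl work-up
Reagents that add atoms: none
Why: Wittig olefination with the carboxylate-bearing ylide, which with aromatic aldehydes should favour the E-configured β,γ-unsaturated acid; the alkene geometry is erased in step 9 in any case.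

Step 5
Reactants: 8 (3E)-4-[4-(benzyloxy)-3-methoxyphenyl]but-3-enoic acid, 9 (4R)-4-benzyl-1,3-oxazolidin-2-one
Product: 11 (4R)-4-benzyl-3-[(3E)-4-[4-(benzyloxy)-3-methoxyphenyl]but-3-enoyl]-1,3-oxazolidin-2-one, via pivalic mixed anhydride 10 (not isolated)
Conditions: PivCl, Et3N, THF, −20 °C; then 9, LiCl, −20 to 20 °C
Reagents that add atoms: none
Why: N-acylation of the oxazolidinone through the mixed pivalic anhydride, mild enough that the styrene-conjugated β,γ-alkene should not migrate.

Step 6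
Reactants: 11 (4R)-4-benzyl-3-[(3E)-4-[4-(benzyloxy)-3-methoxyphenyl]but-3-enoyl]-1,3-oxazolidin-2-one, 4 4-(benzyloxy)-3,5-dimethoxybenzyl bromide
Product: 13 (4R)-4-benzyl-3-[(2R,3E)-4-[4-(benzyloxy)-3-methoxyphenyl]-2-[[4-(benzyloxy)-3,5-dimethoxyphenyl]methyl]but-3-enoyl]-1,3-oxazolidin-2-one, via sodium Z-enolate 12 (not isolated)
Conditions: NaN(SiMe3)2 (1.05 equiv), THF, −78 °C; then 4, −78 to −40 °C; AcOH quench
Reagents that add atoms: none
Why: Evans alkylation of the chelated Z-dienolate, which should react at its α-carbon with the benzylic bromide on the face opposite the benzyl group of the (R)-oxazolidinone and so set the (R) centre that becomes C4 of the lactone.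

Step 7
Reactants: 13 (4R)-4-benzyl-3-[(2R,3E)-4-[4-(benzyloxy)-3-methoxyphenyl]-2-[[4-(benzyloxy)-3,5-dimethoxyphenyl]methyl]but-3-enoyl]-1,3-oxazolidin-2-one
Product: 14 (2R,3E)-4-[4-(benzyloxy)-3-methoxyphenyl]-2-[[4-(benzyloxy)-3,5-dimethoxyphenyl]methyl]but-3-en-1-ol
Conditions: LiBH4, H2O (1 equiv), Et2O, 0 °C
Reagents that add atoms: none
Why: Reductive cleavage of the N-acyl oxazolidinone by lithium borohydride gives the primary alcohol, releases the auxiliary and should leave the α-stereocentre and the alkene untouched.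

Step 8
Reactants: 14 (2R,3E)-4-[4-(benzyloxy)-3-methoxyphenyl]-2-[[4-(benzyloxy)-3,5-dimethoxyphenyl]methyl]but-3-en-1-ol
Product: 15 1-(benzyloxy)-4-[(1E,3R)-3-[[4-(benzyloxy)-3,5-dimethoxyphenyl]methyl]-4-chlorobut-1-en-1-yl]-2-methoxybenzene
Conditions: PPh3, NCS, THF, 0 to 20 °C
Reagents that add atoms: N-chlorosuccinimide, O=C1CCC(=O)N1Cl
Why: Appel-type chlorination in which chloride displaces the alkoxyphosphonium group at the primary carbon by SN2, so the adjacent stereocentre is not involved.

Step 9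
Reactants: 15 1-(benzyloxy)-4-[(1E,3R)-3-[[4-(benzyloxy)-3,5-dimethoxyphenyl]methyl]-4-chlorobut-1-en-1-yl]-2-methoxybenzene
Product: 18 (3R,4R)-3-[[4-(benzyloxy)-3-methoxyphenyl]methyl]-4-[[4-(benzyloxy)-3,5-dimethoxyphenyl]methyl]oxolan-2-one, via potassium chlorobutanoate 16 (not isolated), via C3-epimeric lactone 17 (not isolated)
Conditions: HCO2K (5 equiv), 4CzIPN (2,4,5,6-tetra(carbazol-9-yl)isophthalonitrile, 2 mol %), 2,4,6-triisopropylbenzenethiol (20 mol %), DMSO, 450 nm LEDs, 25 °C; then DBU, 60 °C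
Reagents that add atoms: potassium formate (HCO2K), [K+].[O-]C=O
Why: Proposed new method: a photoinitiated, thiol-mediated radical chain is proposed in which the thiyl radical abstracts the formyl hydrogen of formate, the resulting carbon dioxide radical anion adds to the styrene carbon remote from the guaiacyl ring (future C3) to give the guaiacyl-stabilised benzylic radical, the thiol returns hydrogen to that radical, and the potassium carboxylate 16 then displaces the primary chloride on warming, so that C2–C3 and O1–C5 both arise from one formate ion. The closest known reaction type is the thiol-catalysed anti-Markovnikov hydrocarboxylation of styrenes with formate salts under visible light, joined here to the classical lactonisation of a 4-halobutanoate; what is new is their union on an electron-rich 1,2-disubstituted styrene that carries the electrophile. The lactone ring closes in the 5-exo-tet mode by SN2 attack of the carboxylate oxygen on C5. C3 is the only new stereocentre, and the radical addition need not be selective, because DBU equilibrates the epimerisable C3 of 17 under control of the fixed C4 centre toward the trans-3,4-disubstituted lactone, which should be strongly favoured. The step needs C–C bond formation at the homobenzylic alkene carbon, secured by benzylic radical stabilisation from the guaiacyl ring, and survival of the electrophile until the carboxylate exists, secured by a primary β-branched chloride that should be inert to formate and to the hindered thiolate at 25 °C; C4 is not touched and should keep its configuration.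

Step 10
Reactants: 18 (3R,4R)-3-[[4-(benzyloxy)-3-methoxyphenyl]methyl]-4-[[4-(benzyloxy)-3,5-dimethoxyphenyl]methyl]oxolan-2-one
Product: 19 (3R,4R)-3-[(4-hydroxy-3-methoxyphenyl)methyl]-4-[(4-hydroxy-3,5-dimethoxyphenyl)methyl]oxolan-2-one
Conditions: H2 (1 atm), 10% Pd/C, EtOAc–EtOH, 20 °C
Reagents that add atoms: none
Why: Hydrogenolysis of both aryl benzyl ethers over palladium on carbon, under which the lactone and the two stereocentres should be unaffected.

**Compound list**

1 | syringaldehyde (4-hydroxy-3,5-dimethoxybenzaldehyde) | COc1cc(C=O)cc(OC)c1O | starting material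
2 | 4-(benzyloxy)-3,5-dimethoxybenzaldehyde | COc1cc(C=O)cc(OC)c1OCc1ccccc1 | intermediate
3 | [4-(benzyloxy)-3,5-dimethoxyphenyl]methanol | COc1cc(CO)cc(OC)c1OCc1ccccc1 | intermediate
4 | 4-(benzyloxy)-3,5-dimethoxybenzyl bromide | COc1cc(CBr)cc(OC)c1OCc1ccccc1 | intermediate
5 | 4-(benzyloxy)-3-methoxybenzaldehyde (O-benzylvanillin) | COc1cc(C=O)ccc1OCc1ccccc1 | starting material
6 | (2-carboxyethyl)triphenylphosphonium bromide | [Br-].OC(=O)CC[P+](c1ccccc1)(c1ccccc1)c1ccccc1 | starting material
7 | sodium 3-(triphenylphosphoranylidene)propanoate (ylide, not isolated) | [Na+].[O-]C(=O)CC=P(c1ccccc1)(c1ccccc1)c1ccccc1 | intermediate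
8 | (3E)-4-[4-(benzyloxy)-3-methoxyphenyl]but-3-enoic acid | OC(=O)C/C=C/c1ccc(OCc2ccccc2)c(OC)c1 | intermediate
9 | (4R)-4-benzyl-1,3-oxazolidin-2-one | O=C1N[C@H](Cc2ccccc2)CO1 | starting material
10 | (3E)-4-[4-(benzyloxy)-3-methoxyphenyl]but-3-enoic pivalic anhydride (not isolated) | CC(C)(C)C(=O)OC(=O)C/C=C/c1ccc(OCc2ccccc2)c(OC)c1 | intermediate
11 | (4R)-4-benzyl-3-[(3E)-4-[4-(benzyloxy)-3-methoxyphenyl]but-3-enoyl]-1,3-oxazolidin-2-one | O=C(C/C=C/c1ccc(OCc2ccccc2)c(OC)c1)N1[C@H](Cc2ccccc2)COC1=O | intermediate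
12 | sodium Z-enolate of 11 (not isolated) | [Na+].[O-]/C(=C\C=C\c1ccc(OCc2ccccc2)c(OC)c1)N1[C@H](Cc2ccccc2)COC1=O | intermediate
13 | (4R)-4-benzyl-3-[(2R,3E)-4-[4-(benzyloxy)-3-methoxyphenyl]-2-[[4-(benzyloxy)-3,5-dimethoxyphenyl]methyl]but-3-enoyl]-1,3-oxazolidin-2-one | O=C([C@H](Cc1cc(OC)c(OCc2ccccc2)c(OC)c1)/C=C/c1ccc(OCc2ccccc2)c(OC)c1)N1[C@H](Cc2ccccc2)COC1=O | intermediate
14 | (2R,3E)-4-[4-(benzyloxy)-3-methoxyphenyl]-2-[[4-(benzyloxy)-3,5-dimethoxyphenyl]methyl]but-3-en-1-ol | OC[C@H](Cc1cc(OC)c(OCc2ccccc2)c(OC)c1)/C=C/c1ccc(OCc2ccccc2)c(OC)c1 | intermediate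
15 | 1-(benzyloxy)-4-[(1E,3R)-3-[[4-(benzyloxy)-3,5-dimethoxyphenyl]methyl]-4-chlorobut-1-en-1-yl]-2-methoxybenzene | ClC[C@H](Cc1cc(OC)c(OCc2ccccc2)c(OC)c1)/C=C/c1ccc(OCc2ccccc2)c(OC)c1 | intermediate
16 | potassium (3R)-2-[[4-(benzyloxy)-3-methoxyphenyl]methyl]-3-[[4-(benzyloxy)-3,5-dimethoxyphenyl]methyl]-4-chlorobutanoate, both C2 epimers (not isolated) | [K+].[O-]C(=O)C(Cc1ccc(OCc2ccccc2)c(OC)c1)[C@H](CCl)Cc1cc(OC)c(OCc2ccccc2)c(OC)c1 | intermediate
17 | (4R)-3-[[4-(benzyloxy)-3-methoxyphenyl]methyl]-4-[[4-(benzyloxy)-3,5-dimethoxyphenyl]methyl]oxolan-2-one, C3 epimers (not isolated) | COc1cc(CC2C(=O)OC[C@@H]2Cc2cc(OC)c(OCc3ccccc3)c(OC)c2)ccc1OCc1ccccc1 | intermediate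
18 | (3R,4R)-3-[[4-(benzyloxy)-3-methoxyphenyl]methyl]-4-[[4-(benzyloxy)-3,5-dimethoxyphenyl]methyl]oxolan-2-one | COc1cc(C[C@H]2C(=O)OC[C@@H]2Cc2cc(OC)c(OCc3ccccc3)c(OC)c2)ccc1OCc1ccccc1 | intermediate
19 | (3R,4R)-3-[(4-hydroxy-3-methoxyphenyl)methyl]-4-[(4-hydroxy-3,5-dimethoxyphenyl)methyl]oxolan-2-one | COc1cc(C[C@H]2C(=O)OC[C@@H]2Cc2cc(OC)c(O)c(OC)c2)ccc1O | target

**Totals**

Total step count: 10. Longest linear sequence: 8 steps (steps 1, 2, 3, 6, 7, 8, 9, 10).

**Steps most likely to fail**

Step 9 (proposed new method). Three processes may go wrong: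
- addition of the nucleophilic carbon dioxide radical anion to the electron-rich, 1,2-disubstituted styrene may be slow;
- the allylic stereocentre may erode by reversible hydrogen abstraction by the thiyl radical before the alkene is consumed;
- the chloride may be consumed by thiolate before carboxylation.

Fallback by known chemistry, setting out from oxazolidinone 9, bromide 4 and aldehyde 5 and returning at lactone 18:
- Oxazolidinone 9 is acylated with 4-tert-butoxy-4-oxobutanoic acid (PivCl, Et3N, LiCl) to give tert-butyl 4-[(4R)-4-benzyl-2-oxo-1,3-oxazolidin-3-yl]-4-oxobutanoate F1.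
- Its sodium imide enolate (NaN(SiMe3)2, THF, −78 °C) is alkylated with bromide 4 to give tert-butyl (3R)-4-[(4R)-4-benzyl-2-oxo-1,3-oxazolidin-3-yl]-3-[[4-(benzyloxy)-3,5-dimethoxyphenyl]methyl]-4-oxobutanoate F2.
- LiBH4 removes the auxiliary to give tert-butyl (3R)-3-[[4-(benzyloxy)-3,5-dimethoxyphenyl]methyl]-4-hydroxybutanoate F3, which should lactonise with catalytic TsOH in toluene to (4R)-4-[[4-(benzyloxy)-3,5-dimethoxyphenyl]methyl]oxolan-2-one F4.
- Separately, aldehyde 5 is reduced (NaBH4) to [4-(benzyloxy)-3-methoxyphenyl]methanol F5 and brominated (PBr3) to 4-(benzyloxy)-3-methoxybenzyl bromide F6.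
- The lithium enolate of F4 (LiN(SiMe3)2, THF, −78 °C) should be alkylated by F6 anti to the C4 substituent to give the trans lactone 18.

Step 6. The dienolate alkylation may lose regiocontrol (γ-attack), and the doubly activated α-centre of the product may epimerise or the alkene may move into conjugation.

Fallback, setting out from bromide 4 and aldehyde 5 and returning at alcohol 14:
- Bromide 4 is converted (Mg, Et2O, 0 °C) into [4-(benzyloxy)-3,5-dimethoxybenzyl]magnesium bromide F7.
- Copper-catalysed asymmetric allylic alkylation in the SN2′ sense of (E)-(4-bromobut-2-enyloxy)(tert-butyl)dimethylsilane (CuBr·SMe2, Taniaphos-type ferrocenyl diphosphine, the enantiomer that delivers the R product, CH2Cl2, −78 °C) should give tert-butyl[[(2R)-2-[[4-(benzyloxy)-3,5-dimethoxyphenyl]methyl]but-3-en-1-yl]oxy]dimethylsilane F8.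
- Aldehyde 5 is methylenated (Ph3P=CH2, THF) to 1-(benzyloxy)-4-ethenyl-2-methoxybenzene F9.
- Cross metathesis of F8 with F9 (second-generation Grubbs catalyst, CH2Cl2, 40 °C) should give the E-configured tert-butyldimethylsilyl ether of 14 F10.
- Bu4NF in THF frees alcohol 14.

Step 4. The E/Z control of the Wittig reaction may be poor, and the phosphonium salt may fragment by retro-Michael loss of triphenylphosphine under base.

Fallback, setting out from aldehyde 5 and returning at acid 8:
- Wittig reaction of 5 with (methoxymethyl)triphenylphosphonium chloride and KOtBu gives the enol ether 1-(benzyloxy)-2-methoxy-4-(2-methoxyethenyl)benzene F11.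
- Hydrolysis with aqueous HCl in THF gives 2-[4-(benzyloxy)-3-methoxyphenyl]acetaldehyde F12.
- Knoevenagel–Doebner condensation of F12 with malonic acid under the β,γ-selective modification (piperidinium acetate, DMSO, 100 °C), with decarboxylation, should give the E-configured acid 8.

**Further compounds**

F1 | step 9 | tert-butyl 4-[(4R)-4-benzyl-2-oxo-1,3-oxazolidin-3-yl]-4-oxobutanoate | CC(C)(C)OC(=O)CCC(=O)N1[C@H](Cc2ccccc2)COC1=O
F2 | step 9 | tert-butyl (3R)-4-[(4R)-4-benzyl-2-oxo-1,3-oxazolidin-3-yl]-3-[[4-(benzyloxy)-3,5-dimethoxyphenyl]methyl]-4-oxobutanoate | CC(C)(C)OC(=O)C[C@@H](Cc1cc(OC)c(OCc2ccccc2)c(OC)c1)C(=O)N1[C@H](Cc2ccccc2)COC1=O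
F3 | step 9 | tert-butyl (3R)-3-[[4-(benzyloxy)-3,5-dimethoxyphenyl]methyl]-4-hydroxybutanoate | CC(C)(C)OC(=O)C[C@@H](Cc1cc(OC)c(OCc2ccccc2)c(OC)c1)CO
F4 | step 9 | (4R)-4-[[4-(benzyloxy)-3,5-dimethoxyphenyl]methyl]oxolan-2-one | O=C1OC[C@H](Cc2cc(OC)c(OCc3ccccc3)c(OC)c2)C1
F5 | step 9 | [4-(benzyloxy)-3-methoxyphenyl]methanol | COc1cc(CO)ccc1OCc1ccccc1
F6 | step 9 | 4-(benzyloxy)-3-methoxybenzyl bromide | COc1cc(CBr)ccc1OCc1ccccc1
F7 | step 6 | [4-(benzyloxy)-3,5-dimethoxybenzyl]magnesium bromide | COc1cc(C[Mg]Br)cc(OC)c1OCc1ccccc1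
F8 | step 6 | tert-butyl[[(2R)-2-[[4-(benzyloxy)-3,5-dimethoxyphenyl]methyl]but-3-en-1-yl]oxy]dimethylsilane | C=C[C@@H](Cc1cc(OC)c(OCc2ccccc2)c(OC)c1)CO[Si](C)(C)C(C)(C)C
F9 | step 6 | 1-(benzyloxy)-4-ethenyl-2-methoxybenzene | C=Cc1ccc(OCc2ccccc2)c(OC)c1
F10 | step 6 | tert-butyldimethylsilyl ether of 14 | CC(C)(C)[Si](C)(C)OC[C@H](Cc1cc(OC)c(OCc2ccccc2)c(OC)c1)/C=C/c1ccc(OCc2ccccc2)c(OC)c1
F11 | step 4 | 1-(benzyloxy)-2-methoxy-4-(2-methoxyethenyl)benzene (E/Z mixture) | COC=Cc1ccc(OCc2ccccc2)c(OC)c1
F12 | step 4 | 2-[4-(benzyloxy)-3-methoxyphenyl]acetaldehyde | O=CCc1ccc(OCc2ccccc2)c(OC)c1
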